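## Retrosynthetic overview

1. Target 22 ⇐ macrocyclic bis(β-keto ester) 19 by ester acidolysis and double decarboxylation; the four enolizable centres (C1, C3, C1′, C3′) are set last by equilibration.
2. 19 ⇐ two C-alkylations of quinolizidinone β-keto esters by the ω-halopentyl chain of the other half: first between the halves (13 + 15), then as the 16-membered ring closure (17 → 19).
3. Ring A of each half ⇐ aza-Michael addition to methyl methacrylate, then Dieckmann condensation on a 2,3-disubstituted piperidine (ring B); no Mannich ring closure is used.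
4. Bold element: the halves are pseudo-enantiomers, (9R,9aR) against (9S,9aR), so both enantiomers of one racemic cis-piperidine 6 are used: 7 unchanged for half B, 8 after cis-to-trans inversion at its α-amino carbon for half A.
5. Ring order: ring B of both halves (one pyridine hydrogenation) → ring A of half A → ring A of half B → 16-membered carbocycle.

Assumption: the SMILES defines the target; locants follow quinolizidine numbering (C1, C2=O, C3–Me, C4, N5, C6–C9, C9a), half A is (1S,3S,9R,9aR), half B (primed locants) is (1′R,3′S,9′S,9a′R), and the absolute configurations of 7 and 8 are assigned after the separation by X-ray analysis of a salt.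

## Route

Step 1
Reactants: 1 3-bromo-2-methylpyridine; 2 di-tert-butyl dicarbonate
Product: 3 tert-butyl 2-(3-bromopyridin-2-yl)acetate
Conditions: LiN(i-Pr)2 (2.1 equiv), THF, −78 °C; then 2, −78 → 0 °C; AcOH quench
Reagents that add atoms: none
Why: Lateral (picolyl) lithiation followed by Claisen-type C-acylation with the dicarbonate, the second equivalent of base storing the more acidic product as its enolate so that it is acylated only once; no stereocentre is formed.

Step 2
Reactants: 3 tert-butyl 2-(3-bromopyridin-2-yl)acetate; 4 pent-4-yn-1-ol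
Product: 5 tert-butyl 2-[3-(5-hydroxypent-1-yn-1-yl)pyridin-2-yl]acetate
Conditions: PdCl2(PPh3)2 (3 mol %), CuI (5 mol %), Et3N/THF, 60 °C
Reagents that add atoms: none
Why: Sonogashira coupling of the 3-bromopyridine brings in all five chain carbons and the terminal oxygen in one operation; no stereocentre is formed.

Step 3
Reactants: 5 tert-butyl 2-[3-(5-hydroxypent-1-yn-1-yl)pyridin-2-yl]acetate
Product: 6 racemic cis-piperidine, tert-butyl 2-[(2S*,3S*)-3-(5-hydroxypentyl)piperidin-2-yl]acetate
Conditions: H2 (5 bar), PtO2 (10 mol %), AcOH, 25 °C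
Reagents that add atoms: none
Why: Heterogeneous catalytic hydrogenation saturates the alkyne and the protonated pyridine ring, and delivery of all hydrogens from the catalyst face sets C2 and C3 cis (relative configuration only, racemate) while the tert-butyl ester and the alcohol survive.

Step 4
Reactants: 6 racemic cis-piperidine
Product: 7 tert-butyl 2-[(2S,3S)-3-(5-hydroxypentyl)piperidin-2-yl]acetate
Conditions: preparative SFC, amylose tris(3,5-dimethylphenylcarbamate) phase, CO2/MeOH/Et2NH, 40 °C, MS-triggered collection of the (2S,3S) fraction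
Reagents that add atoms: none
Why: Resolution by chromatography on a chiral stationary phase (no bond is made or broken) fixes the absolute configuration of half B, C2/C3 of 7 becoming C9a/C9 with (9aR,9S).

Step 5
Reactants: 6 racemic cis-piperidine
Product: 8 tert-butyl 2-[(2R,3R)-3-(5-hydroxypentyl)piperidin-2-yl]acetate
Conditions: same SFC separation as in step 4, collection of the (2R,3R) fraction
Reagents that add atoms: none
Why: The antipode from the same chromatographic resolution is the entry to half A, so neither enantiomer of 6 is discarded.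

Step 6
Reactants: 8 tert-butyl 2-[(2R,3R)-3-(5-hydroxypentyl)piperidin-2-yl]acetate
Product: 9 tert-butyl 2-[(2S,3R)-3-(5-hydroxypentyl)piperidin-2-yl]acetate (trans)
Conditions: [Ir{dF(CF3)ppy}2(dtbpy)]PF6 (1 mol %), PhSH (1 equiv), MeOH, blue LEDs, 25 °C
Reagents that add atoms: none
Why: Photoredox/thiol hydrogen-atom-transfer epimerization of the α-amino C–H bond reversibly planarizes C2 and funnels the cis isomer to the more stable trans-diequatorial one, while C3 (not α to nitrogen) is untouched, so (2R,3R) becomes (2S,3R), the (9R,9aR) pattern of half A.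

Step 7
Reactants: 9 tert-butyl 2-[(2S,3R)-3-(5-hydroxypentyl)piperidin-2-yl]acetate; 10 methyl methacrylate
Product: 11 methyl 3-[(2S,3R)-2-(2-tert-butoxy-2-oxoethyl)-3-(5-hydroxypentyl)piperidin-1-yl]-2-methylpropanoate (both epimers at the propanoate α-carbon)
Conditions: 10 (10 equiv), MeOH, 65 °C, sealed tube, 72 h
Reagents that add atoms: none
Why: Aza-Michael addition of the secondary amine (nitrogen reacts in preference to the alcohol under neutral conditions); the new centre is formed unselectively but becomes the enolizable C3, which is set in step 15.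

Step 8
Reactants: 11 aza-Michael adduct of half A
Product: 12 methyl 3-[(2S,3R)-2-(2-tert-butoxy-2-oxoethyl)-3-(5-chloropentyl)piperidin-1-yl]-2-methylpropanoate
Conditions: PPh3, N-chlorosuccinimide, CH2Cl2, 0 °C (phosphonium salt formed first), then 11, 0 → 25 °C
Reagents that add atoms: N-chlorosuccinimide, O=C1CCC(=O)N1Cl
Why: Appel-type chlorination (SN2 displacement on the alkoxyphosphonium ion) turns the alcohol into a primary chloride, a latent electrophile that stays inert in steps 9, 12 and 13; no stereocentre is affected.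

Step 9
Reactants: 12 chloro diester of half A
Product: 13 tert-butyl (9R,9aR)-9-(5-chloropentyl)-3-methyl-2-oxooctahydro-2H-quinolizine-1-carboxylate (keto/enol and C1/C3 epimer mixture)
Conditions: LiN(SiMe3)2 (2.5 equiv), THF, −78 → 0 °C; AcOH quench
Reagents that add atoms: none
Why: Dieckmann condensation in which the enolate of the tert-butyl acetate arm attacks the more electrophilic methyl ester, the only mode that gives an enolizable β-keto ester (driven by enolate formation), closing ring A of half A without touching C9 or C9a.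

Step 10
Reactants: 7 tert-butyl 2-[(2S,3S)-3-(5-hydroxypentyl)piperidin-2-yl]acetate; 10 methyl methacrylate
Product: 14 methyl 3-[(2S,3S)-2-(2-tert-butoxy-2-oxoethyl)-3-(5-hydroxypentyl)piperidin-1-yl]-2-methylpropanoate (both epimers at the propanoate α-carbon)
Conditions: 10 (10 equiv), MeOH, 65 °C, sealed tube, 72 h
Reagents that add atoms: none
Why: Aza-Michael addition as in step 7, the new centre again being the later C3′ that is set in step 15.

Step 11
Reactants: 14 aza-Michael adduct of half B
Product: 15 methyl 3-[(2S,3S)-2-(2-tert-butoxy-2-oxoethyl)-3-(5-iodopentyl)piperidin-1-yl]-2-methylpropanoate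
Conditions: PPh3, iodine, imidazole, CH2Cl2, 0 °C; used at once
Reagents that add atoms: iodine, [I][I]
Why: Appel iodination (SN2 on the alkoxyphosphonium ion) gives the reactive primary iodide, which is used immediately because the molecule also holds a tertiary amine.

Step 12
Reactants: 13 β-keto ester of half A; 15 iodo diester of half B
Product: 16 tert-butyl (9R,9aR)-1-{5-[(2S,3S)-2-(2-tert-butoxy-2-oxoethyl)-1-(3-methoxy-2-methyl-3-oxopropyl)piperidin-3-yl]pentyl}-9-(5-chloropentyl)-3-methyl-2-oxooctahydro-2H-quinolizine-1-carboxylate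
Conditions: Cs2CO3 (1.5 equiv), MeCN, 30 °C
Reagents that add atoms: none
Why: SN2 C-alkylation of the β-keto ester enolate, in which only the iodide reacts (the chloride is far slower at 30 °C) and the simple esters of 15 are not deprotonated by carbonate; the new quaternary C1 has no stereochemical consequence because it is erased in step 15.

Step 13
Reactants: 16 heterodimer
Product: 17 tert-butyl (9R,9aR)-1-{5-[(9S,9aR)-1-(tert-butoxycarbonyl)-3-methyl-2-oxooctahydro-2H-quinolizin-9-yl]pentyl}-9-(5-chloropentyl)-3-methyl-2-oxooctahydro-2H-quinolizine-1-carboxylate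
Conditions: LiN(SiMe3)2 (3.5 equiv), THF, −78 → −20 °C; AcOH quench
Reagents that add atoms: none
Why: Second Dieckmann condensation closes ring A of half B with the same regiochemical logic as step 9, the extra base holding the ketone of half A as its C3 enolate so that the non-enolizable β-keto ester there is shielded from retro-Claisen attack by LiOMe.

Step 14
Reactants: 17 chloro bis(β-keto ester)
Product: 19 macrocyclic bis(tert-butyl β-keto ester), via iodide 18 (not isolated)
Conditions: Cs2CO3 (3 equiv), NaI (5 equiv), MeCN, 70 °C, syringe-pump addition to 1 mM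
Reagents that add atoms: none
Why: Finkelstein exchange followed by intramolecular SN2 C-alkylation of the only acidic C–H (C1′ of half B) under high dilution closes the 16-membered carbocycle head-to-tail, the quaternary centre formed being erased in step 15.

Step 15
Reactants: 19 macrocyclic bis(tert-butyl β-keto ester)
Product: 22 target CNP0268544.8, via diacid 20 (not isolated), via ketone epimer mixture 21 (not isolated)
Conditions: TFA/CH2Cl2 (1:2), 25 °C; evaporate, toluene, 60 °C; NaHCO3 (aq) wash; K2CO3 (20 mol %), MeOH, 25 °C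
Reagents that add atoms: none
Why: Acidolysis of the tert-butyl esters, decarboxylation of the β-keto acids and base-catalysed enolization (thermodynamic epimerization) set the four α-centres: in each trans-fused quinolizidinone the methyl is equatorial (3S, 3′S), and the C1 chain takes the position that avoids the peri (syn-pentane) clash with the C9 chain, axial in half A (1S) and equatorial in half B (1′R), while protonated nitrogen in the acid phase and mild base at 25 °C leave C9a untouched.

## Compound list

1 | 3-bromo-2-methylpyridine | Cc1ncccc1Br | starting material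
2 | di-tert-butyl dicarbonate | CC(C)(C)OC(=O)OC(=O)OC(C)(C)C | starting material
3 | tert-butyl 2-(3-bromopyridin-2-yl)acetate | CC(C)(C)OC(=O)Cc1ncccc1Br | intermediate
4 | pent-4-yn-1-ol | OCCCC#C | starting material
5 | tert-butyl 2-[3-(5-hydroxypent-1-yn-1-yl)pyridin-2-yl]acetate | CC(C)(C)OC(=O)Cc1ncccc1C#CCCCO | intermediate
6 | racemic cis tert-butyl 2-[(2S*,3S*)-3-(5-hydroxypentyl)piperidin-2-yl]acetate (one enantiomer drawn) | N1CCC[C@H](CCCCCO)[C@@H]1CC(=O)OC(C)(C)C | intermediate
7 | tert-butyl 2-[(2S,3S)-3-(5-hydroxypentyl)piperidin-2-yl]acetate (cis) | N1CCC[C@H](CCCCCO)[C@@H]1CC(=O)OC(C)(C)C | intermediate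
8 | tert-butyl 2-[(2R,3R)-3-(5-hydroxypentyl)piperidin-2-yl]acetate (cis) | N1CCC[C@@H](CCCCCO)[C@H]1CC(=O)OC(C)(C)C | intermediate
9 | tert-butyl 2-[(2S,3R)-3-(5-hydroxypentyl)piperidin-2-yl]acetate (trans) | N1CCC[C@@H](CCCCCO)[C@@H]1CC(=O)OC(C)(C)C | intermediate
10 | methyl methacrylate | C=C(C)C(=O)OC | starting material
11 | methyl 3-[(2S,3R)-2-(2-tert-butoxy-2-oxoethyl)-3-(5-hydroxypentyl)piperidin-1-yl]-2-methylpropanoate (propanoate α-carbon unassigned) | COC(=O)C(C)CN1CCC[C@@H](CCCCCO)[C@@H]1CC(=O)OC(C)(C)C | intermediate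
12 | methyl 3-[(2S,3R)-2-(2-tert-butoxy-2-oxoethyl)-3-(5-chloropentyl)piperidin-1-yl]-2-methylpropanoate | COC(=O)C(C)CN1CCC[C@@H](CCCCCCl)[C@@H]1CC(=O)OC(C)(C)C | intermediate
13 | tert-butyl (9R,9aR)-9-(5-chloropentyl)-3-methyl-2-oxooctahydro-2H-quinolizine-1-carboxylate (C1/C3 unassigned) | CC1CN2CCC[C@@H](CCCCCCl)[C@@H]2C(C(=O)OC(C)(C)C)C1=O | intermediate
14 | methyl 3-[(2S,3S)-2-(2-tert-butoxy-2-oxoethyl)-3-(5-hydroxypentyl)piperidin-1-yl]-2-methylpropanoate (propanoate α-carbon unassigned) | COC(=O)C(C)CN1CCC[C@H](CCCCCO)[C@@H]1CC(=O)OC(C)(C)C | intermediate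
15 | methyl 3-[(2S,3S)-2-(2-tert-butoxy-2-oxoethyl)-3-(5-iodopentyl)piperidin-1-yl]-2-methylpropanoate | COC(=O)C(C)CN1CCC[C@H](CCCCCI)[C@@H]1CC(=O)OC(C)(C)C | intermediate
16 | heterodimer: 13 alkylated at C1 by the pentyl chain of 15 (half A (9R,9aR); half B piperidine (2S,3S); C1/C3 and the propanoate α-carbon unassigned) | CC1CN2CCC[C@@H](CCCCCCl)[C@@H]2C(C(=O)OC(C)(C)C)(CCCCC[C@H]3CCCN(CC(C)C(=O)OC)[C@H]3CC(=O)OC(C)(C)C)C1=O | intermediate
17 | chloro bis(β-keto ester): half A (9R,9aR) quaternary at C1, half B (9′S,9a′R) with C1′–H, 5-chloropentyl on C9 | CC1CN2CCC[C@@H](CCCCCCl)[C@@H]2C(C(=O)OC(C)(C)C)(CCCCC[C@H]3CCCN4CC(C)C(=O)C(C(=O)OC(C)(C)C)[C@@H]34)C1=O | intermediate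
18 | 5-iodopentyl analogue of 17 (not isolated) | CC1CN2CCC[C@@H](CCCCCI)[C@@H]2C(C(=O)OC(C)(C)C)(CCCCC[C@H]3CCCN4CC(C)C(=O)C(C(=O)OC(C)(C)C)[C@@H]34)C1=O | intermediate
19 | macrocyclic bis(tert-butyl β-keto ester): target ring system with CO2t-Bu on C1 and C1′; (9R,9aR,9′S,9a′R); C1/C3/C1′/C3′ unassigned | CC1CN2CCC[C@@H](CCCCC5)[C@@H]2C(C(=O)OC(C)(C)C)(CCCCC[C@H]3CCCN4CC(C)C(=O)C5(C(=O)OC(C)(C)C)[C@@H]34)C1=O | intermediate
20 | 1,1′-dicarboxylic acid corresponding to 19 (not isolated) | CC1CN2CCC[C@@H](CCCCC5)[C@@H]2C(C(=O)O)(CCCCC[C@H]3CCCN4CC(C)C(=O)C5(C(=O)O)[C@@H]34)C1=O | intermediate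
21 | target constitution with (9R,9aR,9′S,9a′R) fixed and C1/C3/C1′/C3′ as epimer mixture (not isolated) | CC1CN2CCC[C@@H](CCCCC5)[C@@H]2C(CCCCC[C@H]3CCCN4CC(C)C(=O)C5[C@@H]34)C1=O | intermediate
22 | CNP0268544.8, (1S,3S,9R,9aR,1′R,3′S,9′S,9a′R)-bis-quinolizidinone macrocycle | C[C@H]1CN2CCC[C@H]3CCCCC[C@H]4C(=O)[C@@H](C)CN5CCC[C@H](CCCCC[C@H](C1=O)[C@@H]32)[C@H]45 | target

## Step count and risks

Total step count: 15. Longest linear sequence: 12 steps (1, 2, 3, 5, 6, 7, 8, 9, 12, 13, 14, 15).

The three steps most likely to fail: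

Step 14, the macrocyclization. It must form a quaternary carbon next to the ring-fusion carbon in a 16-membered ring, and O-alkylation, oligomerization or retro-Mannich scrambling of C9a in the non-enolizable β-keto ester can compete. The fallback sets out from 17 and comes back at 21. TFA/CH2Cl2 converts 17 into the bis(β-keto acid) chloride F2, which loses CO2 at 60 °C to give the diketone chloride F3. Me2NNH2 with catalytic AcOH in EtOH gives the bis(N,N-dimethylhydrazone) chloride F4, and NaI in MeCN at 70 °C gives the bis(N,N-dimethylhydrazone) iodide F5. LiN(i-Pr)2 (1.1 equiv, THF, −78 → 0 °C, 2 mM) deprotonates the only α-CH2 in the molecule (C1′ of half B), and the azaenolate closes the ring by alkylation at a tertiary instead of a quaternary carbon to give the macrocyclic bis(N,N-dimethylhydrazone) F6. Aqueous oxalic acid hydrolysis gives 21, which is equilibrated as in the last operation of step 15.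

Step 15, the final setting of C1, C3, C1′ and C3′. The outcome rests on solution thermodynamics inside the macrocycle, and basic conditions could in principle also move C9a. The fallback sets out from 21 and comes back at 22. HBr (2.2 equiv) in i-PrOH at 50 °C protonates both nitrogens, which blocks the retro-Mannich pathway, while acid-catalysed enolization interconverts the α-epimers. The least soluble salt, the bis(hydrobromide) of the target F7, is removed by crystallization (crystallization-induced diastereomer transformation), and aqueous NaHCO3 liberates 22.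

Step 6, the cis-to-trans inversion. The photochemical epimerization may stall at a modest trans:cis ratio with this N–H β-amino ester. The fallback sets out from 8 and comes back at 9. KOt-Bu (1 equiv) in t-BuOH/THF at 50 °C opens the β-amino ester by E1cB retro-aza-Michael reaction to tert-butyl (2E,4R)-4-(3-aminopropyl)-9-hydroxynon-2-enoate F1. This recloses by 6-exo-trig aza-Michael addition under thermodynamic control to the trans-piperidine 9; residual cis isomer is separated and recycled.

## Further compounds

F1 | step 6 | tert-butyl (2E,4R)-4-(3-aminopropyl)-9-hydroxynon-2-enoate | NCCC[C@@H](CCCCCO)/C=C/C(=O)OC(C)(C)C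
F2 | step 14 | bis(β-keto acid) chloride (17 with both CO2t-Bu groups as CO2H) | CC1CN2CCC[C@@H](CCCCCCl)[C@@H]2C(C(=O)O)(CCCCC[C@H]3CCCN4CC(C)C(=O)C(C(=O)O)[C@@H]34)C1=O
F3 | step 14 | diketone chloride (17 without both ester groups; C9/C9a of both halves as in 17) | CC1CN2CCC[C@@H](CCCCCCl)[C@@H]2C(CCCCC[C@H]3CCCN4CC(C)C(=O)C[C@@H]34)C1=O
F4 | step 14 | bis(N,N-dimethylhydrazone) chloride | CC1CN2CCC[C@@H](CCCCCCl)[C@@H]2C(CCCCC[C@H]3CCCN4CC(C)C(=NN(C)C)C[C@@H]34)C1=NN(C)C
F5 | step 14 | bis(N,N-dimethylhydrazone) iodide | CC1CN2CCC[C@@H](CCCCCI)[C@@H]2C(CCCCC[C@H]3CCCN4CC(C)C(=NN(C)C)C[C@@H]34)C1=NN(C)C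
F6 | step 14 | macrocyclic bis(N,N-dimethylhydrazone) | CC1CN2CCC[C@@H](CCCCC5)[C@@H]2C(CCCCC[C@H]3CCCN4CC(C)C(=NN(C)C)C5[C@@H]34)C1=NN(C)C
F7 | step 15 | bis(hydrobromide) of the target | C[C@H]1CN2CCC[C@H]3CCCCC[C@H]4C(=O)[C@@H](C)CN5CCC[C@H](CCCCC[C@H](C1=O)[C@@H]32)[C@H]45.Br.Br
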